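**Retrosynthetic overview**
1. Target 17 ⇐ bis-TBS acetate 16 (desilylation) ⇐ allylic alcohol 15 (acetylation).
2. C3–OH and C4–H(OMe) ⇐ methyl dienol ether 13: epoxidation anti to the silyloxy groups, then hydride opening of the epoxy ether with inversion at the ketal carbon.
3. Side-chain CH2–CH= bond ⇐ allylic chloride 10 + (E)-alkenylboronate 12 (allyl–alkenyl Suzuki coupling).
4. Ring–C≡C bond ⇐ dienol ether 3 + alkynyl(phenyl)iodonium salt 8: δ-C–H alkynylation through an alkylidene carbene and a 1,2-alkenyl shift (key step).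
5. 3 ⇐ anisole by enzymatic cis-dihydroxylation, which sets C5 and C6. The only ring is the carbocycle of anisole, dearomatised in step 1; no ring is formed later.

Assumption: ring locants follow the target SMILES (C1 alkynyl carbon, C2 =CH, C3 C–OAc, C4 C–OMe, C5 and C6 C–OH, C6 next to C1), and the NADH used by the dioxygenase in step 1 is recycled by the cells and counted as part of the biocatalyst.

**Route**

Step 1
Reactants: 1 anisole
Product: 2 (1S,2S)-3-methoxycyclohexa-3,5-diene-1,2-diol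
Conditions: E. coli JM109(pDTG601) whole cells (toluene dioxygenase), air, glucose, phosphate buffer pH 7.2, 30 °C; EtOAc extraction at pH 8.5; used crude
Reagents that add atoms: dioxygen O=O
Why: Enzymatic arene cis-dihydroxylation (toluene dioxygenase) delivers both oxygens to one face of the bond next to the substituent and gives the (1S,2S)-diol as for other monosubstituted benzenes, which sets C5 and C6 and places OMe on the future C4.

Step 2
Reactants: 2 (1S,2S)-3-methoxycyclohexa-3,5-diene-1,2-diol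
Product: 3 (5S,6S)-5,6-bis[(tert-butyldimethylsilyl)oxy]-1-methoxycyclohexa-1,3-diene
Conditions: TBSOTf (2.4 equiv), 2,6-lutidine (4 equiv), CH2Cl2, −78 → 0 °C
Reagents that add atoms: tert-butyldimethylsilyl trifluoromethanesulfonate CC(C)(C)[Si](C)(C)OS(=O)(=O)C(F)(F)F
Why: Silyl ether formation under buffered basic conditions protects the cis-diol without exposing the acid-labile dienol ether to aromatisation and touches no stereocentre.

Step 3
Reactants: 4 2-bromoprop-2-en-1-ol; 5 ethynyltrimethylsilane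
Product: 6 2-[(trimethylsilyl)ethynyl]prop-2-en-1-ol
Conditions: PdCl2(PPh3)2 (2 mol%), CuI (4 mol%), iPr2NH, THF, rt
Reagents that add atoms: none
Why: Sonogashira coupling of a vinyl bromide with a terminal alkyne tolerates the free primary alcohol.

Step 4
Reactants: 6 2-[(trimethylsilyl)ethynyl]prop-2-en-1-ol
Product: 7 [3-(chloromethyl)but-3-en-1-yn-1-yl]trimethylsilane
Conditions: PPh3, N-chlorosuccinimide, THF, 0 °C → rt
Reagents that add atoms: N-chlorosuccinimide O=C1CCC(=O)N1Cl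
Why: Appel-type chlorination of a primary allylic alcohol, where the 2-substituted allyl unit is symmetrical so SN2 and SN2′ give the same chloride.

Step 5
Reactants: 7 [3-(chloromethyl)but-3-en-1-yn-1-yl]trimethylsilane
Product: 8 [3-(chloromethyl)but-3-en-1-yn-1-yl](phenyl)iodonium trifluoromethanesulfonate
Conditions: PhI(OAc)2, TfOH, CH2Cl2, 0 °C; then 7, 0 °C; precipitation with Et2O at −30 °C; used fresh
Reagents that add atoms: (diacetoxyiodo)benzene CC(=O)OI(OC(C)=O)c1ccccc1; trifluoromethanesulfonic acid OS(=O)(=O)C(F)(F)F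
Why: Electrophilic ipso-substitution of an alkynylsilane by PhI(OAc)OTf formed in situ is the standard synthesis of alkynyl(phenyl)iodonium triflates.

Step 6
Reactants: 3 (5S,6S)-5,6-bis[(tert-butyldimethylsilyl)oxy]-1-methoxycyclohexa-1,3-diene; 8 [3-(chloromethyl)but-3-en-1-yn-1-yl](phenyl)iodonium trifluoromethanesulfonate
Product: 10 (5S,6S)-5,6-bis[(tert-butyldimethylsilyl)oxy]-1-[3-(chloromethyl)but-3-en-1-yn-1-yl]-4-methoxycyclohexa-1,3-diene, via alkylidene carbene 9 (not isolated)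
Conditions: 2,6-di-tert-butyl-4-methylpyridine (1.5 equiv), CH2Cl2, −78 → −20 °C, 3 in slight excess; Et3N quench
Reagents that add atoms: none
Why: Proposed new method: δ-selective C–H alkynylation of a neutral dienol ether by an alkynyl(aryl)-λ3-iodane, in which the terminal diene carbon (largest HOMO coefficient) adds to Cβ of 8, the iodonium ylide expels PhI to give alkylidene carbene 9, an alkenyl substituent of 9 migrates to the carbene carbon (Fritsch–Buttenberg–Wiechell 1,2-shift) to form the ring–C≡C bond, and loss of the ring proton to the hindered base restores the dienol ether; the closest known reactions are the addition/α-elimination/1,2-shift alkynylations of β-dicarbonyl enolates with alkynyliodonium salts or EBX reagents and the δ-selective Vilsmeier formylation of steroidal 3-alkoxy-3,5-dienes.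

Step 7
Reactants: 11 2-methylbut-3-yn-2-ol
Product: 12 (E)-2-methyl-4-(4,4,5,5-tetramethyl-1,3,2-dioxaborolan-2-yl)but-3-en-2-ol
Conditions: B2pin2 (1.1 equiv), CuCl (5 mol%), Xantphos (5 mol%), NaOtBu (10 mol%), MeOH (2 equiv), THF, rt
Reagents that add atoms: bis(pinacolato)diboron CC1(C)OB(OC1(C)C)B1OC(C)(C)C(C)(C)O1
Why: Copper-catalysed borylcupration–protonation (formal hydroboration) of the terminal alkyne is syn with boron on the terminal carbon, which sets the E alkene.

Step 8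
Reactants: 10 (5S,6S)-5,6-bis[(tert-butyldimethylsilyl)oxy]-1-[3-(chloromethyl)but-3-en-1-yn-1-yl]-4-methoxycyclohexa-1,3-diene; 12 (E)-2-methyl-4-(4,4,5,5-tetramethyl-1,3,2-dioxaborolan-2-yl)but-3-en-2-ol
Product: 13 (3E)-8-{(5S,6S)-5,6-bis[(tert-butyldimethylsilyl)oxy]-4-methoxycyclohexa-1,3-dien-1-yl}-2-methyl-6-methylideneoct-3-en-7-yn-2-ol
Conditions: Pd(PPh3)4 (5 mol%), K3PO4 (3 equiv), THF/H2O 10:1, 45 °C
Reagents that add atoms: none
Why: Suzuki–Miyaura allyl–alkenyl coupling, in which the primary allylic chloride gives a π-allylpalladium with equivalent termini and the alkenylboronate transfers with retention of the E geometry.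

Step 9
Reactants: 13 (3E)-8-{(5S,6S)-5,6-bis[(tert-butyldimethylsilyl)oxy]-4-methoxycyclohexa-1,3-dien-1-yl}-2-methyl-6-methylideneoct-3-en-7-yn-2-ol
Product: 15 (1S,4S,5R,6S)-4,5-bis[(tert-butyldimethylsilyl)oxy]-3-[(5E)-7-hydroxy-7-methyl-3-methylideneoct-5-en-1-yn-1-yl]-6-methoxycyclohex-2-en-1-ol, via epoxy ether 14 (not isolated)
Conditions: DMDO (1.05 equiv, acetone), CH2Cl2, −78 °C; volatiles removed at −40 °C; LiBHEt3 (3 equiv), THF, −78 → −40 °C; H2O
Reagents that add atoms: dimethyldioxirane CC1(C)OO1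
Why: Chemoselective epoxidation of the enol ether double bond (the other ring alkene is deactivated by the alkyne) anti to the silyloxy groups sets C3, and hydride opening of the epoxy ether at the ketal carbon with inversion (as nucleophiles open 1,2-anhydroglycosides trans) sets C4 with OMe cis to the new OH.

Step 10
Reactants: 15 (1S,4S,5R,6S)-4,5-bis[(tert-butyldimethylsilyl)oxy]-3-[(5E)-7-hydroxy-7-methyl-3-methylideneoct-5-en-1-yn-1-yl]-6-methoxycyclohex-2-en-1-ol
Product: 16 (1S,4S,5R,6S)-4,5-bis[(tert-butyldimethylsilyl)oxy]-3-[(5E)-7-hydroxy-7-methyl-3-methylideneoct-5-en-1-yn-1-yl]-6-methoxycyclohex-2-en-1-yl acetate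
Conditions: Ac2O (1.3 equiv), pyridine, DMAP (5 mol%), CH2Cl2, 0 °C
Reagents that add atoms: acetic anhydride CC(=O)OC(C)=O
Why: DMAP-catalysed acylation esterifies the secondary allylic alcohol with retention and leaves the hindered tertiary alcohol untouched.

Step 11
Reactants: 16 (1S,4S,5R,6S)-4,5-bis[(tert-butyldimethylsilyl)oxy]-3-[(5E)-7-hydroxy-7-methyl-3-methylideneoct-5-en-1-yn-1-yl]-6-methoxycyclohex-2-en-1-yl acetate
Product: 17 (1S,4S,5S,6R)-4,5-dihydroxy-3-[(5E)-7-hydroxy-7-methyl-3-methylideneoct-5-en-1-yn-1-yl]-6-methoxycyclohex-2-en-1-yl acetate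
Conditions: HF·pyridine, pyridine, THF, 0 °C → rt
Reagents that add atoms: none
Why: Buffered fluoride desilylation removes both TBS ethers without cleaving the allylic acetate or ionising the tertiary allylic alcohol and touches no stereocentre.

**Compound list**
1 | anisole | COc1ccccc1 | starting material
2 | (1S,2S)-3-methoxycyclohexa-3,5-diene-1,2-diol | COC1=CC=C[C@H](O)[C@@H]1O | intermediate
3 | (5S,6S)-5,6-bis[(tert-butyldimethylsilyl)oxy]-1-methoxycyclohexa-1,3-diene | COC1=CC=C[C@H](O[Si](C)(C)C(C)(C)C)[C@@H]1O[Si](C)(C)C(C)(C)C | intermediate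
4 | 2-bromoprop-2-en-1-ol | OCC(Br)=C | starting material
5 | ethynyltrimethylsilane | C#C[Si](C)(C)C | starting material
6 | 2-[(trimethylsilyl)ethynyl]prop-2-en-1-ol | OCC(=C)C#C[Si](C)(C)C | intermediate
7 | [3-(chloromethyl)but-3-en-1-yn-1-yl]trimethylsilane | ClCC(=C)C#C[Si](C)(C)C | intermediate
8 | [3-(chloromethyl)but-3-en-1-yn-1-yl](phenyl)iodonium trifluoromethanesulfonate | ClCC(=C)C#C[I+]c1ccccc1.[O-]S(=O)(=O)C(F)(F)F | intermediate
9 | alkylidene carbene (ring)(CH2=C(CH2Cl))C=C: with ring = (5S,6S)-5,6-bis(TBSO)-4-methoxycyclohexa-1,3-dien-1-yl; the divalent carbon is the former iodine-bearing carbon of 8 | [C]=C(C(=C)CCl)C1=CC=C(OC)[C@@H](O[Si](C)(C)C(C)(C)C)[C@H]1O[Si](C)(C)C(C)(C)C | intermediate (not isolated)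
10 | (5S,6S)-5,6-bis[(tert-butyldimethylsilyl)oxy]-1-[3-(chloromethyl)but-3-en-1-yn-1-yl]-4-methoxycyclohexa-1,3-diene | ClCC(=C)C#CC1=CC=C(OC)[C@@H](O[Si](C)(C)C(C)(C)C)[C@H]1O[Si](C)(C)C(C)(C)C | intermediate
11 | 2-methylbut-3-yn-2-ol | CC(C)(O)C#C | starting material
12 | (E)-2-methyl-4-(4,4,5,5-tetramethyl-1,3,2-dioxaborolan-2-yl)but-3-en-2-ol | CC(C)(O)/C=C/B1OC(C)(C)C(C)(C)O1 | intermediate
13 | (3E)-8-{(5S,6S)-5,6-bis[(tert-butyldimethylsilyl)oxy]-4-methoxycyclohexa-1,3-dien-1-yl}-2-methyl-6-methylideneoct-3-en-7-yn-2-ol | C=C(C#CC1=CC=C(OC)[C@@H](O[Si](C)(C)C(C)(C)C)[C@H]1O[Si](C)(C)C(C)(C)C)C/C=C/C(C)(C)O | intermediate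
14 | epoxy ether of 13: ring C3–C4 oxirane on the face opposite both OTBS groups, C4 carrying OMe | C=C(C#CC1=C[C@@H]2O[C@]2(OC)[C@@H](O[Si](C)(C)C(C)(C)C)[C@H]1O[Si](C)(C)C(C)(C)C)C/C=C/C(C)(C)O | intermediate (not isolated)
15 | (1S,4S,5R,6S)-4,5-bis[(tert-butyldimethylsilyl)oxy]-3-[(5E)-7-hydroxy-7-methyl-3-methylideneoct-5-en-1-yn-1-yl]-6-methoxycyclohex-2-en-1-ol | C=C(C#CC1=C[C@H](O)[C@H](OC)[C@@H](O[Si](C)(C)C(C)(C)C)[C@H]1O[Si](C)(C)C(C)(C)C)C/C=C/C(C)(C)O | intermediate
16 | (1S,4S,5R,6S)-4,5-bis[(tert-butyldimethylsilyl)oxy]-3-[(5E)-7-hydroxy-7-methyl-3-methylideneoct-5-en-1-yn-1-yl]-6-methoxycyclohex-2-en-1-yl acetate | C=C(C#CC1=C[C@H](OC(C)=O)[C@H](OC)[C@@H](O[Si](C)(C)C(C)(C)C)[C@H]1O[Si](C)(C)C(C)(C)C)C/C=C/C(C)(C)O | intermediate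
17 | (1S,4S,5S,6R)-4,5-dihydroxy-3-[(5E)-7-hydroxy-7-methyl-3-methylideneoct-5-en-1-yn-1-yl]-6-methoxycyclohex-2-en-1-yl acetate | C=C(C#CC1=C[C@H](OC(C)=O)[C@H](OC)[C@@H](O)[C@H]1O)C/C=C/C(C)(C)O | target

**Step count**
Total: 11 steps. Longest linear sequence: 8 steps (steps 3, 4, 5, 6, 8, 9, 10, 11 from 4 and 5); 7 steps from anisole.

**Steps most likely to fail**

Step 6 (the proposed new alkynylation). The dienol ether may be too weak a nucleophile, may react at the α-carbon, or may add to the alkene terminus of 8. The fallback uses only known chemistry, sets out from 3 and comes back at 13, so that steps 3–6 and 8 are not needed. Vilsmeier–Haack formylation of 3 (POCl3, DMF, 0 °C; aq. NaOAc), well known at the δ-carbon of 3-alkoxy-3,5-dienes, gives (5S,6S)-5,6-bis[(tert-butyldimethylsilyl)oxy]-4-methoxycyclohexa-1,3-diene-1-carbaldehyde F4. Ohira–Bestmann homologation (dimethyl (1-diazo-2-oxopropyl)phosphonate, K2CO3, MeOH) converts it into (5S,6S)-5,6-bis[(tert-butyldimethylsilyl)oxy]-1-ethynyl-4-methoxycyclohexa-1,3-diene F5. In parallel, Suzuki allylation of 12 with 2,3-dibromoprop-1-ene F6 (Pd(PPh3)4, K3PO4, THF/H2O), which reacts at the allylic bromide, gives (3E)-6-bromo-2-methylhepta-3,6-dien-2-ol F7. Sonogashira coupling of F5 with F7 then gives 13.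

Step 9 (epoxidation and hydride opening). The dioxirane may attack the enyne double bond instead, or the hydride may be delivered to C4 with retention. The fallback sets out from 10, before the acid-labile tertiary allylic alcohol is present, and comes back at 16, replacing steps 8–10. It fixes C4 by neighbouring-group participation, but it still relies on epoxidation of the enol ether bond. DMDO in CH2Cl2/MeOH (−78 → −20 °C) epoxidises the enol ether and methanol opens the epoxy ether in situ to (1S,4S,5S)-4,5-bis[(tert-butyldimethylsilyl)oxy]-3-[3-(chloromethyl)but-3-en-1-yn-1-yl]-6,6-dimethoxycyclohex-2-en-1-ol F8. Acetylation (Ac2O, pyridine, DMAP) gives the corresponding acetate (1S,4S,5S)-4,5-bis[(tert-butyldimethylsilyl)oxy]-3-[3-(chloromethyl)but-3-en-1-yn-1-yl]-6,6-dimethoxycyclohex-2-en-1-yl acetate F9. Ionic reduction (Et3SiH, TMSOTf, CH2Cl2, −40 °C) passes through the acetoxonium ion, so hydride enters trans to the acetate and gives (1S,4S,5R,6S)-4,5-bis[(tert-butyldimethylsilyl)oxy]-3-[3-(chloromethyl)but-3-en-1-yn-1-yl]-6-methoxycyclohex-2-en-1-yl acetate F10. Suzuki coupling of F10 with 12 under the conditions of step 8 gives 16.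

Step 1 (dioxygenation of anisole). The diol 2 is formed in modest titre alongside O-demethylation to phenol and aromatises easily. The fallback replaces 1 and 2 and comes back at 3. It sets out from bromobenzene F1, whose dioxygenation with the same strain is robust and gives (1S,2S)-3-bromocyclohexa-3,5-diene-1,2-diol F2 with the same spatial sense. Silylation (TBSOTf, 2,6-lutidine) gives (5S,6S)-1-bromo-5,6-bis[(tert-butyldimethylsilyl)oxy]cyclohexa-1,3-diene F3. Copper-catalysed C–O coupling of the vinyl bromide with methanol (CuI, 3,4,7,8-tetramethyl-1,10-phenanthroline, Cs2CO3, MeOH/toluene, 80 °C) then gives 3.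

**Further compounds**
F1 | step 1 | bromobenzene | Brc1ccccc1
F2 | step 1 | (1S,2S)-3-bromocyclohexa-3,5-diene-1,2-diol | BrC1=CC=C[C@H](O)[C@@H]1O
F3 | step 1 | (5S,6S)-1-bromo-5,6-bis[(tert-butyldimethylsilyl)oxy]cyclohexa-1,3-diene | BrC1=CC=C[C@H](O[Si](C)(C)C(C)(C)C)[C@@H]1O[Si](C)(C)C(C)(C)C
F4 | step 6 | (5S,6S)-5,6-bis[(tert-butyldimethylsilyl)oxy]-4-methoxycyclohexa-1,3-diene-1-carbaldehyde | O=CC1=CC=C(OC)[C@@H](O[Si](C)(C)C(C)(C)C)[C@H]1O[Si](C)(C)C(C)(C)C
F5 | step 6 | (5S,6S)-5,6-bis[(tert-butyldimethylsilyl)oxy]-1-ethynyl-4-methoxycyclohexa-1,3-diene | C#CC1=CC=C(OC)[C@@H](O[Si](C)(C)C(C)(C)C)[C@H]1O[Si](C)(C)C(C)(C)C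
F6 | step 6 | 2,3-dibromoprop-1-ene | BrCC(Br)=C
F7 | step 6 | (3E)-6-bromo-2-methylhepta-3,6-dien-2-ol | CC(C)(O)/C=C/CC(Br)=C
F8 | step 9 | (1S,4S,5S)-4,5-bis[(tert-butyldimethylsilyl)oxy]-3-[3-(chloromethyl)but-3-en-1-yn-1-yl]-6,6-dimethoxycyclohex-2-en-1-ol | ClCC(=C)C#CC1=C[C@H](O)C(OC)(OC)[C@@H](O[Si](C)(C)C(C)(C)C)[C@H]1O[Si](C)(C)C(C)(C)C
F9 | step 9 | (1S,4S,5S)-4,5-bis[(tert-butyldimethylsilyl)oxy]-3-[3-(chloromethyl)but-3-en-1-yn-1-yl]-6,6-dimethoxycyclohex-2-en-1-yl acetate | ClCC(=C)C#CC1=C[C@H](OC(C)=O)C(OC)(OC)[C@@H](O[Si](C)(C)C(C)(C)C)[C@H]1O[Si](C)(C)C(C)(C)C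
F10 | step 9 | (1S,4S,5R,6S)-4,5-bis[(tert-butyldimethylsilyl)oxy]-3-[3-(chloromethyl)but-3-en-1-yn-1-yl]-6-methoxycyclohex-2-en-1-yl acetate | ClCC(=C)C#CC1=C[C@H](OC(C)=O)[C@H](OC)[C@@H](O[Si](C)(C)C(C)(C)C)[C@H]1O[Si](C)(C)C(C)(C)C
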